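The numbers in the tables were generated by integration with constants of no real substance; the scatter is artificial.

The pitfall was to scale the rate of the grey run in proportion to its charge of free catalyst, a factor of 0.500, although no earlier run changes that charge, so the proportion was an untested assumption.

| setting | grey | flask |
|---|---|---|
| left-handed substrate | 0.20 M | 0.20 M |
| right-handed substrate | 0.20 M | 0.20 M |
| gas | 10 mM (held) | 10 mM (held) |
| free catalyst | 0.60 mM | 0.30 mM |
| racemization catalyst | 4 mM | 4.0 mM |
| impurity | 54 µM | 54 µM |
| remark | run made earlier |  |
| time |  | 12 min |

grey run (percent of the left-handed substrate and right-handed substrate together charged)

| time / min | left-handed substrate / % | right-handed substrate / % |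
|---|---|---|
| 0.200 | 49 | 46 |
| 0.667 | 44 | 43 |
| 1.00 | 43 | 44 |
| 1.50 | 39 | 40 |
| 2.50 | 34 | 34 |

(readings scatter by 1.5 percentage points)

- free catalyst is single-handed; left-handed substrate and right-handed substrate are mirror images of each other, charged as a racemate, each of them at the stated concentration
- at the start none of coupling partner is dissolved
- the analysis behind the earlier runs scatters by 1.5 percentage points, standard deviation
- steps under discussion: coupling partner + free catalyst + left-handed substrate -> free catalyst + left-handed product; coupling partner + free catalyst + right-handed substrate -> free catalyst + right-handed product; left-handed substrate + racemization catalyst <-> right-handed substrate + racemization catalyst; gas <-> coupling partner; free catalyst + impurity -> spent catalyst A; free catalyst -> spent catalyst B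
- an excess is the difference of the two amounts in percent of their sum
- an excess is below zero if the other one leads
- no earlier run changes the charge of free catalyst; that part of a forecast is a guess

- part of the left-handed substrate and right-handed substrate charged together that has reacted at 12 min
- excess of left-handed product over right-handed product in the product at 12 min
- excess of right-handed substrate over left-handed substrate among what is left of the two at 12 min

The working catalyst, 0.246 mM in this flask against 0.546 mM in the grey run, is the charge of free catalyst less [impurity], taken mole for mole. I read a pseudo-first-order constant from the last grey readings, then asked which input moved conversion at 12 min: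

k = 0.154 /min

rate proportional to working catalyst: 56.6%

[impurity] ignored, rate proportional to charge: 60.4%

k unchanged by the catalyst: 84.3%

Ignoring [impurity] shifted my answer by 3.8 percentage points, but the catalyst order shifted it by 28 points, which is more. [racemization catalyst] matched the grey run. I committed to the span 56.6% to 84.3%. The grey run read substrates, not products, so I set no product excess.

The forecast gave conversion 52% (36% to 70%), below my lower end, product excess 0% (−70% to 70%) and substrate excess 0% (−4% to 4%), noting: “Substrate order and catalyst order are also assumptions.”

The flask gave conversion 78.1%, product excess 27.7% and substrate excess 0.0488%.

    coupling partner + free catalyst + left-handed substrate → free catalyst + left-handed product (k = 2300 /M²/s)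
    coupling partner + free catalyst + right-handed substrate → free catalyst + right-handed product (k = 1300 /M²/s)
    left-handed substrate + racemization catalyst ⇌ right-handed substrate + racemization catalyst, rate k3*[racemization catalyst]*[left-handed substrate] forward; the back reaction follows from the equilibrium constant (k = 140 /M/s)
    gas ⇌ coupling partner, rate k4*(csat - [coupling partner]) (kL = 0.140 /s)
    free catalyst + impurity → spent catalyst A (k = 15000 /M/s)
    free catalyst → spent catalyst B (k = 9.40 × 10⁻⁴ /s)

In this flask, [coupling partner] stood at 0.00490 M after 1.20 min, below saturation. At 12 min, free catalyst and spent catalyst B together held 82.0% of the charge, and 0.246 mM is 82.0% of it. The neighbour charged with 1.2 × 10⁻⁴ M of free catalyst has 0.0660 mM working catalyst, 55.0% of its charge, and its span runs from 20.0% to 84.3%. That neighbour gave conversion 40.0%, with free catalyst and spent catalyst B together at 55.0% and product excess 27.8%.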